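The route forms the C1–C2 bond of the cyclobutane last. Both ring CH carbons of that bond carry an alkynyl group, so each can exist briefly as a propargyl-stabilised radical, and the four-membered ring can therefore be reached from a five-membered one by cutting out its nitrogen atom. In one operation the key step turns a cis-2,5-dialkynylpyrrolidine into the cis-1,2-dialkynylcyclobutane: it forms C1–C2, closes the cyclobutane and hands on the cis arrangement of the two CH centres. Its precursor is the free NH pyrrolidine that already carries both (2,2'-bithiophen-5-yl)ethynyl arms at C2 and C5, built from a meso-dibromoadipate, benzylamine and 5-bromo-2,2'-bithiophene.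

Key step: step 6

Remark: the (1R,2S) descriptors of the target define the meso cis-cyclobutane, so no absolute stereocontrol is needed; every pyrrolidine on the way is the meso cis isomer, and the open-chain monoaminated bromide of step 1 is racemic.

Step 1
Reactants: 1 diethyl meso-2,5-dibromoadipate; 2 benzylamine
Product: 4 cis-diethyl 1-benzylpyrrolidine-2,5-dicarboxylate, via monoaminated bromide 3 (not isolated)
Conditions: K2CO3, toluene–H2O, reflux; chromatography
Reagents that add atoms: none
Why: Double SN2 N-alkylation (intermolecular displacement, then 5-exo-tet ring closure) proceeds with inversion at each C–Br carbon, so the meso dibromide should map onto the cis (2S,5R) diester, and any trans isomer arising from bromide-exchange epimerisation is removed by chromatography.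

Step 2
Reactants: 4 cis-diethyl 1-benzylpyrrolidine-2,5-dicarboxylate
Product: 6 1-tert-butyl 2,5-diethyl cis-pyrrolidine-1,2,5-tricarboxylate, via free NH diester 5 (not isolated)
Conditions: H2 (1 atm), Pd(OH)2 on carbon, Boc2O, EtOH, rt
Reagents that add atoms: di-tert-butyl dicarbonate, CC(C)(C)OC(=O)OC(=O)OC(C)(C)C
Why: Hydrogenolysis of the N-benzyl group releases the secondary amine, which is trapped in the same flask as its tert-butyl carbamate, and these neutral conditions leave both α-amino ester stereocentres untouched.

Step 3
Reactants: 6 1-tert-butyl 2,5-diethyl cis-pyrrolidine-1,2,5-tricarboxylate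
Product: 8 cis-tert-butyl 2,5-diethynylpyrrolidine-1-carboxylate, via dialdehyde 7 (not isolated)
Conditions: i-Bu2AlH, CH2Cl2, −78 °C; then MeOH, K2CO3, dimethyl (1-diazo-2-oxopropyl)phosphonate, −78 °C to rt
Reagents that add atoms: dimethyl (1-diazo-2-oxopropyl)phosphonate, CC(=O)C(=[N+]=[N-])P(=O)(OC)OC
Why: At −78 °C i-Bu2AlH stops at the tetrahedral aluminium hemiacetal of each ester, and methanolysis releases dialdehyde 7 straight into the Ohira–Bestmann (Seyferth–Gilbert) homologation, which turns each CHO into C≡CH under mildly basic conditions that N-Boc α-amino aldehydes are known to tolerate without epimerisation, so the cis relationship should be kept.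

Step 4
Reactants: 8 cis-tert-butyl 2,5-diethynylpyrrolidine-1-carboxylate; 9 5-bromo-2,2'-bithiophene (slight excess over two equivalents)
Product: 10 cis-tert-butyl 2,5-bis[(2,2'-bithiophen-5-yl)ethynyl]pyrrolidine-1-carboxylate
Conditions: Pd(PPh3)2Cl2 (cat.), CuI (cat.), Et3N, THF, 50 °C, degassed, dark
Reagents that add atoms: none
Why: Twofold Sonogashira coupling (oxidative addition of zerovalent palladium into the thienyl C–Br bond, transmetalation from the copper acetylide, reductive elimination) should join each terminal alkyne to C5 of a bithiophene, with the carbamate and the two sp3 stereocentres as spectators.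

Step 5
Reactants: 10 cis-tert-butyl 2,5-bis[(2,2'-bithiophen-5-yl)ethynyl]pyrrolidine-1-carboxylate
Product: 12 cis-2,5-bis[(2,2'-bithiophen-5-yl)ethynyl]pyrrolidine, via trimethylsilyl carbamate 11 (not isolated)
Conditions: TMSOTf, 2,6-lutidine, CH2Cl2, 0 °C; then MeOH; aq NaHCO3; used directly
Reagents that add atoms: none
Why: Silyl-triflate carbamate cleavage (exchange of the tert-butyl for a trimethylsilyl carbamate with loss of isobutene, then methanolysis and decarboxylation) frees the NH under buffered, aprotic conditions, chosen so that no strong Brønsted acid can add to the electron-rich bithienyl alkynes, and the stereocentres are not involved.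

Step 6
Reactants: 12 cis-2,5-bis[(2,2'-bithiophen-5-yl)ethynyl]pyrrolidine; 13 N-(benzyloxy)-N-(pivaloyloxy)-4-(trifluoromethyl)benzamide (1.5 equiv)
Product: 17 isocardopatine, via N-aminated amide 14 (not isolated), via 1,1-diazene 15 (not isolated), via singlet 1,4-diradical 16 (not isolated)
Conditions: THF, 45 °C, argon, dark; chromatography at rt in the dark
Reagents that add atoms: none
Why: The secondary amine of 12 attacks the amide nitrogen of 13 and displaces pivalate, and the resulting N-amino-N-benzyloxy amide 14 rearranges by shift of the benzyloxy group to the carbonyl carbon, releasing benzyl 4-(trifluoromethyl)benzoate and 1,1-diazene 15, which loses N2 to give singlet 1,4-diradical 16. The closest known reaction type is the anomeric-amide nitrogen deletion of secondary amines and the stereoretentive 1,1-diazene contraction of 2,5-disubstituted pyrrolidines to cyclobutanes, applied here with two propargylic in place of benzylic radical centres. The cyclobutane, the only ring formed, closes by intramolecular radical–radical recombination of C3 and C6 of the diradical, which become C1 and C2 of the ring. No stereocentre is induced afresh: the cis relationship at C1/C2 is inherited from C2/C5 of the pyrrolidine, because the spin-paired diradical should couple faster than its C–C bonds rotate. The step needs collapse at the propargylic carbons to outrun bond rotation, β-scission into two molecules of 5-(but-3-en-1-ynyl)-2,2'-bithiophene, coupling through the allenyl termini and a [2,3]-shift of 15 onto an alkyne; the singlet spin state and the two-carbon tether that holds C3 and C6 close favour collapse, and the last two paths would have to form strained cyclic allenes. Double propargylic stabilisation should let N2 leave at 45 °C, well below the onset of Cope rearrangement of the cis-dialkynylcyclobutane, the slim alkynyl groups leave the nitrogen open to the reagent, and since 13 is an aminating agent and not an oxidant the bithiophenes should stay intact.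

Compound list
1 | diethyl meso-2,5-dibromoadipate (2R,5S) | CCOC(=O)[C@H](Br)CC[C@H](Br)C(=O)OCC | starting material
2 | benzylamine | NCc1ccccc1 | starting material
3 | diethyl (2S*,5S*)-2-(benzylamino)-5-bromohexanedioate (racemic, one enantiomer drawn; formed in situ in step 1) | CCOC(=O)[C@@H](NCc1ccccc1)CC[C@H](Br)C(=O)OCC | intermediate
4 | cis-diethyl 1-benzylpyrrolidine-2,5-dicarboxylate (2S,5R; meso) | CCOC(=O)[C@@H]1CC[C@H](C(=O)OCC)N1Cc1ccccc1 | intermediate
5 | cis-diethyl pyrrolidine-2,5-dicarboxylate (formed in situ in step 2) | CCOC(=O)[C@@H]1CC[C@H](C(=O)OCC)N1 | intermediate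
6 | 1-tert-butyl 2,5-diethyl cis-pyrrolidine-1,2,5-tricarboxylate (N-Boc cis-diester) | CCOC(=O)[C@@H]1CC[C@H](C(=O)OCC)N1C(=O)OC(C)(C)C | intermediate
7 | cis-tert-butyl 2,5-diformylpyrrolidine-1-carboxylate (formed in situ in step 3) | O=C[C@@H]1CC[C@H](C=O)N1C(=O)OC(C)(C)C | intermediate
8 | cis-tert-butyl 2,5-diethynylpyrrolidine-1-carboxylate | C#C[C@@H]1CC[C@H](C#C)N1C(=O)OC(C)(C)C | intermediate
9 | 5-bromo-2,2'-bithiophene | Brc1ccc(-c2cccs2)s1 | starting material
10 | cis-tert-butyl 2,5-bis[(2,2'-bithiophen-5-yl)ethynyl]pyrrolidine-1-carboxylate | C(#C[C@@H]1CC[C@H](C#Cc2ccc(-c3cccs3)s2)N1C(=O)OC(C)(C)C)c1ccc(-c2cccs2)s1 | intermediate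
11 | trimethylsilyl cis-2,5-bis[(2,2'-bithiophen-5-yl)ethynyl]pyrrolidine-1-carboxylate (formed in situ in step 5) | C(#C[C@@H]1CC[C@H](C#Cc2ccc(-c3cccs3)s2)N1C(=O)O[Si](C)(C)C)c1ccc(-c2cccs2)s1 | intermediate
12 | cis-2,5-bis[(2,2'-bithiophen-5-yl)ethynyl]pyrrolidine (2S,5R; meso) | C(#C[C@@H]1CC[C@H](C#Cc2ccc(-c3cccs3)s2)N1)c1ccc(-c2cccs2)s1 | intermediate
13 | N-(benzyloxy)-N-(pivaloyloxy)-4-(trifluoromethyl)benzamide | O=C(c1ccc(cc1)C(F)(F)F)N(OCc1ccccc1)OC(=O)C(C)(C)C | starting material
14 | N-(benzyloxy)-N-{cis-2,5-bis[(2,2'-bithiophen-5-yl)ethynyl]pyrrolidin-1-yl}-4-(trifluoromethyl)benzamide (formed in situ in step 6) | C(#C[C@@H]1CC[C@H](C#Cc2ccc(-c3cccs3)s2)N1N(OCc1ccccc1)C(=O)c1ccc(cc1)C(F)(F)F)c1ccc(-c2cccs2)s1 | intermediate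
15 | 1,1-diazene of 12: cis-2,5-bis[(2,2'-bithiophen-5-yl)ethynyl]pyrrolidin-1-ium-1-ylideneazanide (formed in situ in step 6) | C(#C[C@@H]1CC[C@H](C#Cc2ccc(-c3cccs3)s2)[N+]1=[N-])c1ccc(-c2cccs2)s1 | intermediate
16 | 1,8-bis(2,2'-bithiophen-5-yl)octa-1,7-diyne-3,6-diyl, singlet 1,4-diradical (formed in situ in step 6) | C(#C[CH]CC[CH]C#Cc1ccc(-c2cccs2)s1)c1ccc(-c2cccs2)s1 | intermediate
17 | isocardopatine, cis-1,2-bis[(2,2'-bithiophen-5-yl)ethynyl]cyclobutane (1R,2S; meso) | C(#C[C@@H]1CC[C@@H]1C#Cc1ccc(-c2cccs2)s1)c1ccc(-c2cccs2)s1 | target

Total step count: 6 steps.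
Longest linear sequence: 6 steps (from 1 to 17).

Steps most likely to fail

1. Step 6 (ring contraction). The diradical may fragment into two enyne molecules or rotate before it closes, so that the cis geometry is lost, or the N-amination may be sluggish. The fallback gives up the late C1–C2 bond formation and buys the four-membered ring. It sets out from 5-bromo-2,2'-bithiophene 9 together with purchased cis-cyclobutane-1,2-dicarboxylic anhydride F1 and comes back to the route at target 17. LiAlH4 in THF should reduce the anhydride to cis-1,2-bis(hydroxymethyl)cyclobutane F2. Dess–Martin periodinane buffered with NaHCO3 should oxidise it to cis-cyclobutane-1,2-dicarbaldehyde F3 without base-induced epimerisation. Corey–Fuchs olefination (CBr4, PPh3, CH2Cl2, 0 °C) should give cis-1,2-bis(2,2-dibromovinyl)cyclobutane F4, and n-BuLi in THF at −78 °C followed by aqueous NH4Cl should give cis-1,2-diethynylcyclobutane F5, which is volatile and would be carried on as a solution. The Sonogashira conditions of step 4 with 9 should then deliver 17.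

2. Step 3 (ester to alkyne in one flask). Over-reduction past the aldehyde stage, incomplete reduction of one ester, or epimerisation at C2/C5 during the basic homologation could erode the material. The fallback separates the redox steps and avoids base at the aldehyde stage. It sets out from diester 6 and comes back at diyne 8. LiBH4 in THF should reduce both esters fully to cis-tert-butyl 2,5-bis(hydroxymethyl)pyrrolidine-1-carboxylate F6. Swern oxidation at −78 °C should give dialdehyde 7, this time isolated and used crude. Corey–Fuchs olefination (CBr4, PPh3, CH2Cl2, 0 °C) should give cis-tert-butyl 2,5-bis(2,2-dibromovinyl)pyrrolidine-1-carboxylate F7, and n-BuLi in THF at −78 °C should convert it into 8.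

3. Step 5 (carbamate removal). Acid- or silyl-induced addition to the bithienyl alkynes, or incomplete cleavage of the hindered carbamate, may occur. The fallback changes the order of events so that the carbamate is removed before any electron-rich arene is present. It sets out from diyne 8 and comes back at pyrrolidine 12. HCl in dioxane at 0 °C should give cis-2,5-diethynylpyrrolidine hydrochloride F8, since unactivated terminal alkynes do not add HCl under these conditions. Sonogashira coupling of this salt with 9 under the step 4 conditions, with extra Et3N to free the amine, should give 12 directly.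

Further compounds
F1 | step 6 | cis-cyclobutane-1,2-dicarboxylic anhydride, 3-oxabicyclo[3.2.0]heptane-2,4-dione (purchased) | O=C2OC(=O)[C@@H]1CC[C@@H]12
F2 | step 6 | cis-1,2-bis(hydroxymethyl)cyclobutane | OC[C@@H]1CC[C@@H]1CO
F3 | step 6 | cis-cyclobutane-1,2-dicarbaldehyde | O=C[C@@H]1CC[C@@H]1C=O
F4 | step 6 | cis-1,2-bis(2,2-dibromovinyl)cyclobutane | BrC(Br)=C[C@@H]1CC[C@@H]1C=C(Br)Br
F5 | step 6 | cis-1,2-diethynylcyclobutane | C#C[C@@H]1CC[C@@H]1C#C
F6 | step 3 | cis-tert-butyl 2,5-bis(hydroxymethyl)pyrrolidine-1-carboxylate | OC[C@@H]1CC[C@H](CO)N1C(=O)OC(C)(C)C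
F7 | step 3 | cis-tert-butyl 2,5-bis(2,2-dibromovinyl)pyrrolidine-1-carboxylate | BrC(Br)=C[C@@H]1CC[C@H](C=C(Br)Br)N1C(=O)OC(C)(C)C
F8 | step 5 | cis-2,5-diethynylpyrrolidine hydrochloride | C#C[C@@H]1CC[C@H](C#C)[NH2+]1.[Cl-]
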